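Wednesday's flask is read at 6.0 min, later than the readings at which complex with two exchanged stands highest in the earlier runs, so I reckon with the fraction left and not the fraction made.

| flask | starting complex | incoming ligand | leaving ligand | remark | time |
|---|---|---|---|---|---|
| delta | 2 mM | 1.7 equiv | 5 equiv | run made earlier |  |
| alpha | 2 mM | 2.5 equiv | 5 equiv | run made earlier |  |
| theta | 2 mM | 2.8 equiv | 5 equiv | run made earlier |  |
| Friday's | 2.0 mM | 3.00 equiv | 5.00 equiv |  | 6.0 min |
| Wednesday's | 2.0 mM | 1.50 equiv | 5.00 equiv |  | 6.0 min |
| Saturday's | 2.0 mM | 4.00 equiv | 5.00 equiv |  | 6.0 min |
- delta (time / min: complex with two exchanged / %, complex with three exchanged / %): 0.333: 2.8, 1.1; 0.667: 4.3, 3.3; 1.33: 4.2, 7.0; 2.00: 5.0, 7.8; 4.00: 3.5, 6.4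
- alpha (time / min: complex with two exchanged / %, complex with three exchanged / %): 0.417: 5.9, 4.0; 1.00: 6.8, 12.6; 2.00: 5.7, 15.6; 3.00: 5.5, 15.5; 4.00: 5.0, 14.0
- theta (time / min: complex with two exchanged / %, complex with three exchanged / %): 0.833: 7.6, 12.6; 1.50: 7.2, 17.2; 2.50: 6.9, 20.0; 3.00: 6.1, 18.9; 4.00: 5.1, 17.5

(readings scatter by 0.5 percentage points)
- a reading or a percentage of complex with three exchanged counts all its forms, free or not
- which of these holds the largest part of the starting complex at the end of Friday's (complex with one exchanged / complex with three exchanged / complex with two exchanged / starting complex)
- which of these holds the largest part of the starting complex at the end of Wednesday's (complex with one exchanged / complex with three exchanged / complex with two exchanged / starting complex)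
- which of these holds the largest part of the starting complex at the end of Saturday's (complex with one exchanged / complex with three exchanged / complex with two exchanged / starting complex)
- amount of complex with two exchanged at the end of Wednesday's, in percent of the starting complex charged

Take the delta run, the nearest to Wednesday's in its charge of incoming ligand. Complex with two exchanged starts steeply, 2.8 % at 0.333 min, then bends at a knee, 4.3 % at 0.667 min. Complex with three exchanged crosses it next: 3.3 % at 0.667 min, but 7.0 % at 1.33 min. The curve of complex with two exchanged tops out in the reading 5.0 % at 2.00 min and stands at 3.5 % at 4.00 min, with no floor in sight. I call survival the fraction of complex with two exchanged still there after 2.00 min of this fade: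

survival = 3.5 % / 5.0 % = 0.700

Between these two runs the reading goes roughly with the charge of incoming ligand: at 4.00 min the alpha run reads 1.43 times the delta reading on 1.47 times the incoming ligand. One more survival step and the scaling to Wednesday's charge give:

n = 3.5 % × 0.700 × 1.50 equiv / 1.7 equiv = 2.16 %

With 0.5 percentage points on each reading, this is a rough figure.

The forecast names starting complex for Friday's, starting complex for Wednesday's and complex with one exchanged for Saturday's, and gives n = 2.3 %: “delta extrapolates to about 2.8% at 6 min, scaled down to about 2.3%”. My figure stands lower.

Among the four species asked, the flask gives complex with three exchanged on Friday's, starting complex on Wednesday's and complex with three exchanged on Saturday's, and n = 2.40 %.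

    complex with two exchanged + incoming ligand ⇌ leaving ligand + complex with three exchanged (K = 12.0, k = 16.0 /M/s)
    starting complex + complex with three exchanged ⇌ idle adduct, settled at all times (K = 100 /M)
    complex with one exchanged → side product (k = 0.0210 /s)
    complex with one exchanged + incoming ligand ⇌ leaving ligand + complex with two exchanged (K = 3.30, k = 4.20 /M/s)
    starting complex + incoming ligand ⇌ leaving ligand + complex with one exchanged (K = 2.50, k = 20.0 /M/s)

On Wednesday's, striking the step from complex with two exchanged back to complex with one exchanged raises n to 10.6 %, and striking the loss of complex with one exchanged to side product raises it to 7.88 %. So part of what holds n down on Wednesday's is that way back acting together with that loss. Taking Wednesday's 2.40 % back one survival step to the same flask stopped at 4.0 min gives 3.43 %; that flask holds 3.25 %.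

The runs were computed for an exercise, noise included.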